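Locants: ring C1 (C=O) to C6, side chain C1′–C16′ starting at ring C5. The retrosynthesis cuts C9′–C10′ together with C11′–CH3 (one operation), then C5–C1′, then C3–CH3.
Enabling feature: in the C10′=C11′ E-olefin the CH3 on C11′ and C9′ on C10′ are cis. This is the pattern left by syn addition of CH3–metal to a terminal alkyne. C9′ is a primary, unbranched carbon nine atoms away from the six-membered ring, so CH3 (from Me3Al), a C8 enyne and a C9′ iodide can be joined in one flask.
Forward order: geranyl acetate is turned into a C11 triene acetate, whose C8′=C9′ vinyl group is the latent C9′ iodide. The only ring is bought as a cyclohexenone monoketal, methylated at C3, then allylated at C5.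
Stereochemistry: C4 and C5 are set together by a dynamic kinetic asymmetric hydrogenation of the racemic C4 ketone (cis, 4R,5R). The C2′ and C6′ olefins come from geraniol and the C10′ olefin from the key step.
Helpers: a dioxolane on C1 and SiEt3 on O4, both removed by dilute acid in the last step.

Key step: step 10

Assumption: the (S)-diphosphine/(R,R)-diamine ruthenium catalyst is taken to give the R carbinol, by analogy with 2,4,4-trimethylcyclohex-2-enone and carvone. If the sense is reversed, the mirror-image catalyst is used.

Step 1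
Reactants: 1 geranyl acetate
Product: 2 (2E,6E)-3,7-dimethyl-8-oxoocta-2,6-dien-1-yl acetate
Conditions: SeO2 (1.1 equiv), 1,4-dioxane, 80 °C
Reagents that add atoms: selenium dioxide, O=[Se]=O
Why: Riley oxidation (ene reaction, then [2,3]-sigmatropic shift) should attack the electron-rich terminal C6=C7 olefin rather than the C2=C3 olefin deactivated by the allylic acetate, functionalise only the methyl group that lies E, and with a full equivalent of SeO2 carry the allylic alcohol on to the E-enal.

Step 2
Reactants: 2 (2E,6E)-3,7-dimethyl-8-oxoocta-2,6-dien-1-yl acetate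
Product: 3 (2E,6E)-3,7-dimethylnona-2,6,8-trien-1-yl acetate
Conditions: Ph3PCH3Br, n-BuLi, THF, 0 °C; then 2, −78 °C to 0 °C
Reagents that add atoms: methyltriphenylphosphonium bromide, C[P+](c1ccccc1)(c1ccccc1)c1ccccc1.[Br-]
Why: Wittig methylenation of the unhindered enal is far faster than attack of the ylide on the acetate and does not touch the two E-olefins, so the aldehyde carbon becomes C8′ and the new CH2 becomes C9′ of a terminal 1,3-diene.

Step 3
Reactants: 4 1,4-dioxaspiro[4.5]dec-6-en-8-one
Product: 5 7-iodo-1,4-dioxaspiro[4.5]dec-6-en-8-one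
Conditions: I2, K2CO3, DMAP (cat.), THF/H2O, rt
Reagents that add atoms: iodine, II
Why: Amine-catalysed alpha-iodination of an enone (Baylis–Hillman-type conjugate addition of DMAP, iodination of the enolate, elimination of DMAP) can only place iodine on the vinylic carbon next to the carbonyl group, and the basic medium spares the dioxolane.

Step 4
Reactants: 5 7-iodo-1,4-dioxaspiro[4.5]dec-6-en-8-one
Product: 6 7-methyl-1,4-dioxaspiro[4.5]dec-6-en-8-one
Conditions: Me2Zn, PdCl2(dppf) (3 mol %), THF, 0 °C to rt
Reagents that add atoms: dimethylzinc, C[Zn]C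
Why: Negishi coupling of an alpha-iodoenone, in which oxidative addition of zerovalent palladium into the activated C(sp2)–I bond and methyl transfer from zinc are fast at room temperature, whereas Me2Zn alone adds neither to the ketone nor to the enone.

Step 5
Reactants: 6 7-methyl-1,4-dioxaspiro[4.5]dec-6-en-8-one; 3 (2E,6E)-3,7-dimethylnona-2,6,8-trien-1-yl acetate
Product: 8 rac-9-[(2E,6E)-3,7-dimethylnona-2,6,8-trien-1-yl]-7-methyl-1,4-dioxaspiro[4.5]dec-6-en-8-one, via potassium enoxyborate 7 (not isolated)
Conditions: KN(SiMe3)2, THF, −78 °C; BEt3, to rt; then 3, Pd(PPh3)4 (5 mol %), THF, rt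
Reagents that add atoms: none
Why: Tsuji–Trost allylation of a ketone enolate tamed as its enoxyborate, in which 6 can be deprotonated only at C9 (the gamma carbon is the ketal carbon), the borate attacks the pi-allylpalladium complex from 3 at its unsubstituted CH2 terminus with retention of the E geometry and without the proton exchange that leads to double allylation, and the stereocentre C9 is formed racemic on purpose because step 6 corrects it.

Step 6
Reactants: 8 rac-9-[(2E,6E)-3,7-dimethylnona-2,6,8-trien-1-yl]-7-methyl-1,4-dioxaspiro[4.5]dec-6-en-8-one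
Product: 9 (8R,9R)-9-[(2E,6E)-3,7-dimethylnona-2,6,8-trien-1-yl]-7-methyl-1,4-dioxaspiro[4.5]dec-6-en-8-ol (OH and side chain cis)
Conditions: H2 (10 atm), RuCl2[(S)-tolbinap][(R,R)-dpen] (0.5 mol %), KOt-Bu (10 mol %), i-PrOH/toluene, 25 °C
Reagents that add atoms: none
Why: Noyori carbonyl-selective asymmetric hydrogenation run as a dynamic kinetic resolution, in which KOt-Bu racemises C9 through the cross-conjugated enolate faster than hydrogen is transferred, the outer-sphere Ru–H/N–H catalyst delivers hydride to the carbonyl face that gives 8R (as with 2,4,4-trisubstituted cyclohexenones) and, approaching anti to the C9 side chain as with 2-alkylcyclohexanones and 2-alkyl-1-tetralones, should consume the 9R enantiomer preferentially, so that both stereocentres are set as the cis pair while every C=C bond is left untouched.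

Step 7
Reactants: 9 (8R,9R)-allylic alcohol
Product: 10 (8R,9R)-9-[(2E,6E)-3,7-dimethylnona-2,6,8-trien-1-yl]-7-methyl-8-(triethylsilyloxy)-1,4-dioxaspiro[4.5]dec-6-ene
Conditions: Et3SiCl, imidazole, CH2Cl2, 0 °C
Reagents that add atoms: chlorotriethylsilane, CC[Si](Cl)(CC)CC
Why: Standard silylation of the secondary allylic alcohol removes the only acidic hydrogen before the organometallic steps, and SiEt3 is chosen because it falls together with the dioxolane in step 11.

Step 8
Reactants: 10 triethylsilyl ether with terminal 1,3-diene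
Product: 12 (8R,9R)-9-[(2E,6E)-9-iodo-3,7-dimethylnona-2,6-dien-1-yl]-7-methyl-8-(triethylsilyloxy)-1,4-dioxaspiro[4.5]dec-6-ene, via alkylzirconocene chloride 11 (not isolated)
Conditions: Cp2Zr(H)Cl (1.3 equiv), THF, rt; then I2, −20 °C
Reagents that add atoms: iodine, II
Why: Hydrozirconation of a 1,3-diene adds Zr–H in 1,2 fashion to the monosubstituted vinyl group only, with zirconium on the terminal carbon C9′ and the three trisubstituted olefins inert to Cp2Zr(H)Cl, and iodinolysis of the C–Zr bond then gives the homoallylic primary iodide.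

Step 9
Reactants: 13 6-methylhept-5-en-2-one
Product: 15 6-methylhept-5-en-1-yne, via enol phosphate 14 (not isolated)
Conditions: LDA (1.1 equiv), THF, −78 °C; ClP(O)(OEt)2, to rt; then LDA (2.2 equiv), −78 °C to rt; H2O
Reagents that add atoms: none
Why: Conversion of a methyl ketone into a terminal alkyne through its kinetic enol phosphate, in which LDA deprotonates the methyl group, O-phosphorylation fixes the terminal enol, and further LDA causes beta-elimination of diethyl phosphate without touching the trisubstituted olefin.

Step 10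
Reactants: 15 6-methylhept-5-en-1-yne; 12 homoallylic iodide
Product: 18 (8R,9R)-7-methyl-9-[(2E,6E,10E)-3,7,11,15-tetramethylhexadeca-2,6,10,14-tetraen-1-yl]-8-(triethylsilyloxy)-1,4-dioxaspiro[4.5]dec-6-ene, via alkenylalane 16 (not isolated), via alkenylzinc bromide 17 (not isolated)
Conditions: 15 (1.6 equiv), Me3Al, Cp2ZrCl2 (0.2 equiv), CH2Cl2, 0 °C to rt; volatiles off in vacuo; THF, ZnBr2, 0 °C; then 12, Pd2(dba)3 (2 mol %), P(c-C5H9)3 (8 mol %), N-methylimidazole, THF/NMP, 60 °C
Reagents that add atoms: trimethylaluminium, C[Al](C)C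
Why: Proposed new method: Cp2ZrCl2-catalysed methylalumination adds CH3 and Al syn across the terminal alkyne of 15, CH3 to the internal carbon (C11′) and Al to the terminal one (C10′), to give E-alkenylalane 16; ZnBr2 takes over the alkenyl group with retention (17), electron-rich phosphine-ligated zerovalent palladium inserts into the primary C9′–I bond of 12 in an SN2 manner, and transmetalation followed by reductive elimination closes C9′–C10′ with retention, so that CH3, enyne and iodide are joined in one flask. The closest known reaction types are the tandem carboalumination/palladium-catalysed coupling of such alanes with aryl, alkenyl, allyl and benzyl halides under zinc-salt cocatalysis and the Negishi coupling of alkenylzinc halides with unactivated primary alkyl iodides under Pd/trialkylphosphine catalysis; only their merger on an unactivated homoallylic iodide is new. No ring is closed and no stereocentre is formed; the stereochemical element created is the E geometry of C10′=C11′, fixed by syn addition and twofold retention, while C4 and C5 of the ring are spectators. The step needs alkenyl-over-methyl transfer, which the faster migration of sp2 carbon from Al to Zn to Pd and the removal of surplus Me3Al in vacuo should secure, and it needs coupling faster than beta-hydride loss from the homoallylpalladium iodide (which would return triene 10), which the bulky, strongly donating phosphine and the excess of 17 should secure. Chemoselectivity rests on the design of 12: C1 is a dioxolane and O4 a silyl ether, so there is no acidic hydrogen and no carbonyl group, the only reactive site is the unbranched C9′–I bond, and the change from CH2Cl2 to THF/NMP with N-methylimidazole ties up the Lewis-acidic Me2AlBr before the ketal meets it.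

Step 11
Reactants: 18 protected tetraene
Product: 19 (4R,5R)-4-hydroxy-3-methyl-5-[(2E,6E,10E)-3,7,11,15-tetramethylhexadeca-2,6,10,14-tetraen-1-yl]cyclohex-2-en-1-one
Conditions: 0.5 M aq HCl, THF, 0 °C to rt
Reagents that add atoms: water, O
Why: Acid hydrolysis, in which the allylic dioxolane ionises readily and the secondary triethylsilyl ether is highly acid-labile, so both helpers should fall under conditions too mild to protonate the trisubstituted olefins, to disturb C4 or C5, or to dehydrate the gamma-hydroxy enone to a phenol.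

Compound list
1 | geranyl acetate, (2E)-3,7-dimethylocta-2,6-dien-1-yl acetate | CC(C)=CCC/C(C)=C/COC(C)=O | starting material
2 | (2E,6E)-3,7-dimethyl-8-oxoocta-2,6-dien-1-yl acetate | O=C/C(C)=C/CC/C(C)=C/COC(C)=O | intermediate
3 | (2E,6E)-3,7-dimethylnona-2,6,8-trien-1-yl acetate | C=C/C(C)=C/CC/C(C)=C/COC(C)=O | intermediate
4 | 1,4-dioxaspiro[4.5]dec-6-en-8-one | O=C1CCC2(OCCO2)C=C1 | starting material
5 | 7-iodo-1,4-dioxaspiro[4.5]dec-6-en-8-one | O=C1CCC2(OCCO2)C=C1I | intermediate
6 | 7-methyl-1,4-dioxaspiro[4.5]dec-6-en-8-one | O=C1CCC2(OCCO2)C=C1C | intermediate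
7 | potassium triethyl[(7-methyl-1,4-dioxaspiro[4.5]deca-6,8-dien-8-yl)oxy]borate (formed in the flask) | CC[B-](CC)(CC)OC1=CCC2(OCCO2)C=C1C.[K+] | intermediate
8 | rac-9-[(2E,6E)-3,7-dimethylnona-2,6,8-trien-1-yl]-7-methyl-1,4-dioxaspiro[4.5]dec-6-en-8-one | C=C/C(C)=C/CC/C(C)=C/CC1CC2(OCCO2)C=C(C)C1=O | intermediate
9 | (8R,9R)-9-[(2E,6E)-3,7-dimethylnona-2,6,8-trien-1-yl]-7-methyl-1,4-dioxaspiro[4.5]dec-6-en-8-ol (cis) | C=C/C(C)=C/CC/C(C)=C/C[C@@H]1CC2(OCCO2)C=C(C)[C@@H]1O | intermediate
10 | (8R,9R)-9-[(2E,6E)-3,7-dimethylnona-2,6,8-trien-1-yl]-7-methyl-8-(triethylsilyloxy)-1,4-dioxaspiro[4.5]dec-6-ene | C=C/C(C)=C/CC/C(C)=C/C[C@@H]1CC2(OCCO2)C=C(C)[C@@H]1O[Si](CC)(CC)CC | intermediate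
11 | chlorobis(cyclopentadienyl)zirconium C9′-alkyl derived from 10 (formed in the flask; cyclopentadienyl rings written sigma-bound) | Cl[Zr](CC/C(C)=C/CC/C(C)=C/C[C@@H]1CC2(OCCO2)C=C(C)[C@@H]1O[Si](CC)(CC)CC)(C1C=CC=C1)C1C=CC=C1 | intermediate
12 | (8R,9R)-9-[(2E,6E)-9-iodo-3,7-dimethylnona-2,6-dien-1-yl]-7-methyl-8-(triethylsilyloxy)-1,4-dioxaspiro[4.5]dec-6-ene | ICC/C(C)=C/CC/C(C)=C/C[C@@H]1CC2(OCCO2)C=C(C)[C@@H]1O[Si](CC)(CC)CC | intermediate
13 | 6-methylhept-5-en-2-one | CC(=O)CCC=C(C)C | starting material
14 | diethyl 6-methylhepta-1,5-dien-2-yl phosphate (formed in the flask) | C=C(CCC=C(C)C)OP(=O)(OCC)OCC | intermediate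
15 | 6-methylhept-5-en-1-yne | C#CCCC=C(C)C | intermediate
16 | [(1E)-2,6-dimethylhepta-1,5-dien-1-yl]dimethylalane (formed in the flask) | CC(C)=CCC/C(C)=C/[Al](C)C | intermediate
17 | [(1E)-2,6-dimethylhepta-1,5-dien-1-yl]zinc bromide (formed in the flask) | CC(C)=CCC/C(C)=C/[Zn]Br | intermediate
18 | (8R,9R)-7-methyl-9-[(2E,6E,10E)-3,7,11,15-tetramethylhexadeca-2,6,10,14-tetraen-1-yl]-8-(triethylsilyloxy)-1,4-dioxaspiro[4.5]dec-6-ene | CC(C)=CCC/C(C)=C/CC/C(C)=C/CC/C(C)=C/C[C@@H]1CC2(OCCO2)C=C(C)[C@@H]1O[Si](CC)(CC)CC | intermediate
19 | (4R,5R)-4-hydroxy-3-methyl-5-[(2E,6E,10E)-3,7,11,15-tetramethylhexadeca-2,6,10,14-tetraen-1-yl]cyclohex-2-en-1-one | CC(C)=CCC/C(C)=C/CC/C(C)=C/CC/C(C)=C/C[C@@H]1CC(=O)C=C(C)[C@@H]1O | target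

Total step count: 11. Longest linear sequence: 8 steps (1, 2, 5, 6, 7, 8, 10, 11). The branch from 4 through steps 3 and 4 is equally long.

Steps most likely to fail

Step 10. Methyl transfer may compete with alkenyl transfer. Beta-hydride loss from the homoallylpalladium species may outrun transmetalation. Residual aluminium Lewis acid may open the allylic ketal. The fallback sets out from 15 and 10, bypasses step 8 and comes back at 18, with the roles of nucleophile and electrophile exchanged. Alkyne 15 is methylaluminated as before (Me3Al, Cp2ZrCl2 cat., CH2Cl2), but the alane is quenched with I2 in THF at −30 °C and (E)-1-iodo-2,6-dimethylhepta-1,5-diene F1 is isolated. Triene 10 is hydroborated at its terminal vinyl group with 9-BBN-H (THF, rt) to the B-alkyl-9-borabicyclo[3.3.1]nonane F2. The two are then joined by B-alkyl Suzuki–Miyaura coupling (PdCl2(dppf), AsPh3, Cs2CO3, DMF/THF/H2O, rt) to give 18 with retention of the E geometry.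

Step 6. Facial selectivity relative to the side chain may be poor. Hydride delivery along the axial trajectory of the half-chair enone may outrun the approach anti to the C9 substituent, which would favour the trans alcohol. The fallback sets out from 8 and comes back at 9. It accepts the trans preference and corrects the carbinol centre by substitution. The mirror-image catalyst RuCl2[(R)-tolbinap][(S,S)-dpen] is used under the same dynamic conditions to make the (8S,9R)-trans alcohol F3, which already has the right configuration at C9. Mitsunobu reaction (4-nitrobenzoic acid, PPh3, DIAD, toluene, 0 °C) inverts C8 to the (8R,9R)-4-nitrobenzoate F4. Methanolysis (K2CO3, MeOH, rt) then gives 9.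

Step 5. Ionisation of the allylic acetate may be sluggish, double allylation may occur, or the E geometry may erode through syn/anti isomerisation of the pi-allylpalladium complex. The fallback sets out from 3 and 6 and comes back at 8. It replaces catalysis by a direct SN2 alkylation. Acetate 3 is methanolysed (K2CO3, MeOH) to (2E,6E)-3,7-dimethylnona-2,6,8-trien-1-ol F5. PBr3 (Et2O, −10 °C) converts this to (2E,6E)-1-bromo-3,7-dimethylnona-2,6,8-triene F6. The kinetic lithium enolate of 6 (LDA, THF/DMPU, −78 °C) is then alkylated with F6 to give 8.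

Further compounds
F1 | step 10 | (E)-1-iodo-2,6-dimethylhepta-1,5-diene | CC(C)=CCC/C(C)=C/I
F2 | step 10 | B-alkyl-9-borabicyclo[3.3.1]nonane from hydroboration of 10 at C9′ | B3(C4CCCC3CCC4)CC/C(C)=C/CC/C(C)=C/C[C@@H]1CC2(OCCO2)C=C(C)[C@@H]1O[Si](CC)(CC)CC
F3 | step 6 | (8S,9R)-9-[(2E,6E)-3,7-dimethylnona-2,6,8-trien-1-yl]-7-methyl-1,4-dioxaspiro[4.5]dec-6-en-8-ol (trans) | C=C/C(C)=C/CC/C(C)=C/C[C@@H]1CC2(OCCO2)C=C(C)[C@H]1O
F4 | step 6 | (8R,9R)-9-[(2E,6E)-3,7-dimethylnona-2,6,8-trien-1-yl]-7-methyl-1,4-dioxaspiro[4.5]dec-6-en-8-yl 4-nitrobenzoate | C=C/C(C)=C/CC/C(C)=C/C[C@@H]1CC2(OCCO2)C=C(C)[C@@H]1OC(=O)c1ccc(cc1)[N+](=O)[O-]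
F5 | step 5 | (2E,6E)-3,7-dimethylnona-2,6,8-trien-1-ol | C=C/C(C)=C/CC/C(C)=C/CO
F6 | step 5 | (2E,6E)-1-bromo-3,7-dimethylnona-2,6,8-triene | C=C/C(C)=C/CC/C(C)=C/CBr
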